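**Retrosynthetic overview**

1. The acetate goes on last. The C2–O bond and the C3=C4 enol ether are made together from the isomeric enol ether (C2=C3, OMe on C3) by a singlet-oxygen ene reaction on the C8 face. A hydride would enter a C2 ketone from that same open face and give the C2 epimer, so the C2 ketone is not reduced.
2. That enol ether comes from the bicyclo[3.2.1]octane-2,8-dione (C3 methoxylation, enol triflate, reduction), and the dione from the 2-acetoxybicyclo[3.2.1]octan-8-one.
3. Key disconnection: the C8 ketone that bridges the methoxy-bearing bridgehead C1 and the allyl-bearing quaternary bridgehead C5 is the mark of an acid-induced double 1,2-shift of a 1-methoxybicyclo[4.2.0]octan-2-one. The shift makes C5–C8 and C1–C2 and closes the five- and six-membered rings of the bicycle in one step.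
4. The cyclobutane, with C1, C5, C6 and C7, comes from a head-to-head [2+2] photocycloaddition of 6-acetoxy-3-allyl-2-methoxycyclohex-2-enone with (E)-isoeugenol methyl ether. The enone comes from cyclohexane-1,2-dione by O-allylation/Claisen rearrangement, O-methylation, α'-hydroxylation and lipase resolution.
5. Ring order: six-membered carbocycle (bought), cyclobutane (step 6), then the cyclopentane and cyclohexane rings of the bicyclo[3.2.1]octane together (step 7).

Key step: step 7

Remark on locants: cyclobutanes are numbered as bicyclo[4.2.0]octanes (C1 OMe, C2 C=O, C3 OAc, C6 allyl, C7 Me, C8 aryl). All bicyclo[3.2.1]octanes are numbered C1 (OMe bridgehead), C2, C3, C4, C5 (allyl bridgehead), C6 (Me), C7 (aryl), C8 (ketone bridge), also where a systematic name would number otherwise.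

Assumption: the lipase is taken to acylate the (R)-enantiomer of 7. This centre is removed in step 9, so the opposite preference would change only the descriptors of 8 and 10–12.

Remark: a chiral Lewis acid is not used in the photocycloaddition because strong Lewis acids oligomerise the electron-rich propenylbenzene. The absolute configuration is secured by resolution (step 5) and separation of diastereomers (step 6). Recovered (S)-7 can be acetylated and taken through steps 6–9 in the same way, converging at 13.

**Route**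

Step 1
Reactants: 1 cyclohexane-1,2-dione; 2 allyl bromide
Product: 3 2-(allyloxy)cyclohex-2-en-1-one
Conditions: K2CO3, acetone, reflux
Reagents that add atoms: none
Why: Williamson O-alkylation of the enol (diosphenol) form of the dione with a reactive allylic halide under carbonate conditions should give the allyl enol ether.

Step 2
Reactants: 3 2-(allyloxy)cyclohex-2-en-1-one
Product: 4 3-allyl-2-hydroxycyclohex-2-en-1-one
Conditions: xylene, 185 °C, sealed tube
Reagents that add atoms: none
Why: Claisen [3,3]-sigmatropic rearrangement of the allyl enol ether delivers the allyl group to C3, and the 3-allyl-1,2-dione formed should enolise to the fully substituted diosphenol.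

Step 3
Reactants: 4 3-allyl-2-hydroxycyclohex-2-en-1-one
Product: 5 3-allyl-2-methoxycyclohex-2-en-1-one
Conditions: Me2SO4, K2CO3, acetone, reflux
Reagents that add atoms: dimethyl sulfate, COS(=O)(=O)OC
Why: Williamson O-methylation of the acidic diosphenol with a hard methylating agent should trap the more substituted, conjugated enol as the 2-methoxy enone.

Step 4
Reactants: 5 3-allyl-2-methoxycyclohex-2-en-1-one
Product: 7 rac-3-allyl-6-hydroxy-2-methoxycyclohex-2-en-1-one, via lithium enolate 6 (not isolated)
Conditions: LiN(iPr)2, THF, −78 °C; 3-phenyl-2-(phenylsulfonyl)oxaziridine, −78 °C; AcOH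
Reagents that add atoms: 3-phenyl-2-(phenylsulfonyl)oxaziridine, O=S(=O)(c1ccccc1)N1OC1c1ccccc1
Why: Kinetic α'-deprotonation of the enone at C6 and enolate hydroxylation with an N-sulfonyloxaziridine, which leaves both C=C bonds untouched, should give the racemic α'-hydroxy enone.

Step 5
Reactants: 7 rac-3-allyl-6-hydroxy-2-methoxycyclohex-2-en-1-one
Product: 8 (R)-4-allyl-3-methoxy-2-oxocyclohex-3-en-1-yl acetate
Conditions: lipase from Burkholderia cepacia (lipase PS), vinyl acetate, t-BuOMe, 30 °C, stopped near half conversion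
Reagents that add atoms: vinyl acetate, C=COC(C)=O
Why: Lipase-catalysed kinetic resolution by enantioselective transesterification, for which α'-hydroxy enones are an established substrate class, should acetylate one enantiomer and so set C6, the centre that later makes the two faces of the [2+2] adducts separable as diastereomers; (S)-7 is left behind.

Step 6
Reactants: 8 (R)-4-allyl-3-methoxy-2-oxocyclohex-3-en-1-yl acetate; 9 (E)-isoeugenol methyl ether
Product: 10 (1R,3R,6S,7R,8S)-6-allyl-8-(3,4-dimethoxyphenyl)-1-methoxy-7-methyl-2-oxobicyclo[4.2.0]octan-3-yl acetate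
Conditions: 9 (5 equiv), hν (366 nm), CH2Cl2, −40 °C
Reagents that add atoms: none
Why: Enone–alkene [2+2] photocycloaddition through the enone triplet, in which the first bond is expected from the allyl-bearing enone carbon to the CHMe carbon of the conjugated alkene to give the benzylic/α-acyl-α-methoxy 1,4-biradical, which should close head-to-head and cis-fused with the aryl group on the convex face and the methyl group trans to it under the six-membered ring (alkene geometry is lost in the biradical, so E/Z isomerisation of 9 does no harm); the remote acetoxy centre gives no facial control, so 10 is separated by chromatography from the diastereomer of opposite ring configuration and from minor stereo- and regioisomers.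

Step 7
Reactants: 10 (1R,3R,6S,7R,8S)-6-allyl-8-(3,4-dimethoxyphenyl)-1-methoxy-7-methyl-2-oxobicyclo[4.2.0]octan-3-yl acetate
Product: 11 (1S,2R,5S,6R,7S)-5-allyl-7-(3,4-dimethoxyphenyl)-1-methoxy-6-methyl-8-oxobicyclo[3.2.1]octan-2-yl acetate
Conditions: BF3·OEt2 (2 equiv), CH2Cl2, −40 → 0 °C
Reagents that add atoms: none
Why: BF3 bound to the ketone of 10 (C8 of the product) makes this carbon a carbinyl cation beside the cyclobutane, the ring-fusion carbon C5 shifts from C1 to C8 (cyclobutylcarbinyl-to-cyclopentyl ring expansion; this 1,2-shift closes the five-membered ring C1–C7–C6–C5–C8 through the new C5–C8 bond) and leaves a C1 oxocarbenium ion held by the methoxy group, and a pinacol-type 1,2-shift of the acetoxy-bearing C2 from C8 to C1 (new C1–C2 bond) closes the six-membered ring C1–C2–C3–C4–C5–C8 and returns the ketone as the one-carbon bridge. The closest known reaction is the acid-promoted Cargill-type rearrangement of bicyclo[4.2.0]octan-2-ones that carry a substituent on the distal fusion carbon to bicyclo[3.2.1]octan-8-ones, run here on an α-methoxy ketone so that the intermediate cation is an oxocarbenium ion. Both shifts are suprafacial with retention at the migrating carbons, so C5, C6, C7 and C2 keep the configurations set in steps 5 and 6, and the new bridgehead C1 can only form with C2 entering on the face on which the six-membered ring of 10 lay, as the cis ring fusion dictates. The step needs the quaternary fusion carbon to migrate in preference to the benzylic cyclobutane carbon C7 and in preference to heterolysis of the C1–C7 bond; the higher migratory aptitude of the fully substituted carbon, the low temperature and a Lewis acid too weak to cleave aryl methyl ethers are chosen for this, and the acetate (in place of a free or silylated hydroxyl) blocks an acyloin-type hydride shift from C2.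

Step 8
Reactants: 11 (1S,2R,5S,6R,7S)-5-allyl-7-(3,4-dimethoxyphenyl)-1-methoxy-6-methyl-8-oxobicyclo[3.2.1]octan-2-yl acetate
Product: 12 (1S,2R,5S,6R,7S)-5-allyl-7-(3,4-dimethoxyphenyl)-2-hydroxy-1-methoxy-6-methylbicyclo[3.2.1]octan-8-one
Conditions: HCl (cat.), MeOH, 0 °C → rt
Reagents that add atoms: none
Why: Acid-catalysed transesterification should remove the acetate without forming the alkoxide of the β-hydroxy ketone, which could open the C1–C2 bond by retro-aldol cleavage.

Step 9
Reactants: 12 (1S,2R,5S,6R,7S)-5-allyl-7-(3,4-dimethoxyphenyl)-2-hydroxy-1-methoxy-6-methylbicyclo[3.2.1]octan-8-one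
Product: 13 (1S,5S,6R,7S)-5-allyl-7-(3,4-dimethoxyphenyl)-1-methoxy-6-methylbicyclo[3.2.1]octane-2,8-dione
Conditions: Dess–Martin periodinane, CH2Cl2, rt
Reagents that add atoms: none
Why: Dess–Martin oxidation of the secondary alcohol under neutral conditions should give the β-diketone, which cannot enolise at C1, and removes the C2 stereocentre.

Step 10
Reactants: 13 (1S,5S,6R,7S)-5-allyl-7-(3,4-dimethoxyphenyl)-1-methoxy-6-methylbicyclo[3.2.1]octane-2,8-dione
Product: 15 (1R,3S,5R,6R,7S)-5-allyl-7-(3,4-dimethoxyphenyl)-3-hydroxy-1-methoxy-6-methylbicyclo[3.2.1]octane-2,8-dione, via potassium enolate 14 (not isolated)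
Conditions: KN(SiMe3)2, THF, −78 °C; 3-phenyl-2-(phenylsulfonyl)oxaziridine, −78 °C; AcOH
Reagents that add atoms: 3-phenyl-2-(phenylsulfonyl)oxaziridine, O=S(=O)(c1ccccc1)N1OC1c1ccccc1
Why: Only the C2 ketone has α-hydrogens (at C3), so enolate formation is regiospecific, and enolate hydroxylation with the oxaziridine should occur on the C8 face of C3 because the other face is covered by the two-carbon bridge with its endo methyl group.

Step 11
Reactants: 15 (1R,3S,5R,6R,7S)-5-allyl-7-(3,4-dimethoxyphenyl)-3-hydroxy-1-methoxy-6-methylbicyclo[3.2.1]octane-2,8-dione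
Product: 16 (1R,3S,5R,6R,7S)-5-allyl-7-(3,4-dimethoxyphenyl)-1,3-dimethoxy-6-methylbicyclo[3.2.1]octane-2,8-dione
Conditions: CF3SO3Me, 2,6-di-tert-butyl-4-methylpyridine, CH2Cl2, 0 °C → rt
Reagents that add atoms: methyl trifluoromethanesulfonate, COS(=O)(=O)C(F)(F)F
Why: O-methylation of the secondary α-ketol with methyl triflate and a hindered pyridine base avoids alkoxide formation and with it α-ketol shifts and retro-Claisen opening of the β-diketone.

Step 12
Reactants: 16 (1R,3S,5R,6R,7S)-5-allyl-7-(3,4-dimethoxyphenyl)-1,3-dimethoxy-6-methylbicyclo[3.2.1]octane-2,8-dione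
Product: 18 (1S,5R,6R,7S)-5-allyl-7-(3,4-dimethoxyphenyl)-1,3-dimethoxy-6-methyl-8-oxobicyclo[3.2.1]oct-2-en-2-yl trifluoromethanesulfonate, via potassium enolate 17 (not isolated)
Conditions: KN(SiMe3)2, THF, −78 °C; PhN(SO2CF3)2, −78 → 0 °C
Reagents that add atoms: N-phenylbis(trifluoromethanesulfonimide), O=S(=O)(N(c1ccccc1)S(=O)(=O)C(F)(F)F)C(F)(F)F
Why: The single remaining α-hydrogen (C3–H, axial and so aligned with the C2 carbonyl) is removed and the enolate is O-sulfonylated (enol triflate formation), which fixes the double bond at C2=C3 and erases the C3 centre.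

Step 13
Reactants: 18 (1S,5R,6R,7S)-5-allyl-7-(3,4-dimethoxyphenyl)-1,3-dimethoxy-6-methyl-8-oxobicyclo[3.2.1]oct-2-en-2-yl trifluoromethanesulfonate
Product: 19 (1S,5R,6R,7S)-5-allyl-7-(3,4-dimethoxyphenyl)-1,3-dimethoxy-6-methylbicyclo[3.2.1]oct-2-en-8-one
Conditions: Pd(OAc)2 (cat.), PPh3, HCO2H, Et3N, DMF, 60 °C
Reagents that add atoms: none
Why: Palladium-catalysed formate reduction of the enol triflate (hydride transfer to the vinylpalladium intermediate) should replace the triflate by hydrogen without moving the double bond and without touching the C8 ketone or the terminal alkene.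

Step 14
Reactants: 19 (1S,5R,6R,7S)-5-allyl-7-(3,4-dimethoxyphenyl)-1,3-dimethoxy-6-methylbicyclo[3.2.1]oct-2-en-8-one
Product: 21 (1S,2S,5S,6R,7S)-5-allyl-7-(3,4-dimethoxyphenyl)-2-hydroxy-1,3-dimethoxy-6-methylbicyclo[3.2.1]oct-3-en-8-one, via allylic hydroperoxide 20 (not isolated)
Conditions: O2, tetraphenylporphyrin (cat.), hν (visible), CH2Cl2, −40 °C; then PPh3
Reagents that add atoms: oxygen, O=O
Why: Schenck ene reaction of singlet oxygen with the methyl enol ether, in which the only allylic hydrogens are at C4 so that oxygen must bond to C2 while the double bond moves to C3=C4; bonding and hydrogen abstraction are suprafacial and the C7 face of the three-carbon bridge is blocked by the two-carbon bridge with its endo methyl group while the planar C8 carbonyl leaves the other face open, so the C2–O bond should form on the C8 face (2S), and PPh3 then reduces the hydroperoxide to the alcohol.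

Step 15
Reactants: 21 (1S,2S,5S,6R,7S)-5-allyl-7-(3,4-dimethoxyphenyl)-2-hydroxy-1,3-dimethoxy-6-methylbicyclo[3.2.1]oct-3-en-8-one
Product: 22 (1S,2S,5S,6R,7S)-5-allyl-7-(3,4-dimethoxyphenyl)-1,3-dimethoxy-6-methyl-8-oxobicyclo[3.2.1]oct-3-en-2-yl acetate
Conditions: Ac2O, pyridine, DMAP (cat.), CH2Cl2, 0 °C → rt
Reagents that add atoms: acetic anhydride, CC(=O)OC(C)=O
Why: DMAP-catalysed acylation of the secondary allylic alcohol under basic conditions, which the acid-sensitive enol ether tolerates, should give the target without change at any stereocentre.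

**Compound list**

1 | cyclohexane-1,2-dione | O=C1CCCCC1=O | starting material
2 | allyl bromide | C=CCBr | starting material
3 | 2-(allyloxy)cyclohex-2-en-1-one | C=CCOC1=CCCCC1=O | intermediate
4 | 3-allyl-2-hydroxycyclohex-2-en-1-one | C=CCC1=C(O)C(=O)CCC1 | intermediate
5 | 3-allyl-2-methoxycyclohex-2-en-1-one | C=CCC1=C(OC)C(=O)CCC1 | intermediate
6 | lithium 5-allyl-6-methoxycyclohexa-1,5-dien-1-olate (α'-enolate of 5) | C=CCC1=C(OC)C([O-])=CCC1.[Li+] | intermediate (not isolated)
7 | rac-3-allyl-6-hydroxy-2-methoxycyclohex-2-en-1-one | C=CCC1=C(OC)C(=O)C(O)CC1 | intermediate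
8 | (R)-4-allyl-3-methoxy-2-oxocyclohex-3-en-1-yl acetate | C=CCC1=C(OC)C(=O)[C@H](OC(C)=O)CC1 | intermediate
9 | (E)-isoeugenol methyl ether, 1,2-dimethoxy-4-[(E)-prop-1-enyl]benzene | C/C=C/c1ccc(OC)c(OC)c1 | starting material
10 | (1R,3R,6S,7R,8S)-6-allyl-8-(3,4-dimethoxyphenyl)-1-methoxy-7-methyl-2-oxobicyclo[4.2.0]octan-3-yl acetate (cis-fused; aryl cis to OMe on the convex face; methyl trans to aryl) | C=CC[C@]12CC[C@@H](OC(C)=O)C(=O)[C@@]1(OC)[C@H](c1ccc(OC)c(OC)c1)[C@H]2C | intermediate (key-step precursor)
11 | (1S,2R,5S,6R,7S)-5-allyl-7-(3,4-dimethoxyphenyl)-1-methoxy-6-methyl-8-oxobicyclo[3.2.1]octan-2-yl acetate (aryl exo, methyl endo) | C=CC[C@]12CC[C@@H](OC(C)=O)[C@](OC)(C1=O)[C@H](c1ccc(OC)c(OC)c1)[C@H]2C | intermediate (key-step product)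
12 | (1S,2R,5S,6R,7S)-5-allyl-7-(3,4-dimethoxyphenyl)-2-hydroxy-1-methoxy-6-methylbicyclo[3.2.1]octan-8-one | C=CC[C@]12CC[C@@H](O)[C@](OC)(C1=O)[C@H](c1ccc(OC)c(OC)c1)[C@H]2C | intermediate
13 | (1S,5S,6R,7S)-5-allyl-7-(3,4-dimethoxyphenyl)-1-methoxy-6-methylbicyclo[3.2.1]octane-2,8-dione | C=CC[C@]12CCC(=O)[C@](OC)(C1=O)[C@H](c1ccc(OC)c(OC)c1)[C@H]2C | intermediate
14 | potassium 5-allyl-7-(3,4-dimethoxyphenyl)-1-methoxy-6-methyl-8-oxobicyclo[3.2.1]oct-2-en-2-olate (C2 enolate of 13; ring configured as in 13) | C=CC[C@]12CC=C([O-])[C@](OC)(C1=O)[C@H](c1ccc(OC)c(OC)c1)[C@H]2C.[K+] | intermediate (not isolated)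
15 | (1R,3S,5R,6R,7S)-5-allyl-7-(3,4-dimethoxyphenyl)-3-hydroxy-1-methoxy-6-methylbicyclo[3.2.1]octane-2,8-dione (3-OH on the C8 face) | C=CC[C@]12C[C@H](O)C(=O)[C@](OC)(C1=O)[C@H](c1ccc(OC)c(OC)c1)[C@H]2C | intermediate
16 | (1R,3S,5R,6R,7S)-5-allyl-7-(3,4-dimethoxyphenyl)-1,3-dimethoxy-6-methylbicyclo[3.2.1]octane-2,8-dione | C=CC[C@]12C[C@H](OC)C(=O)[C@](OC)(C1=O)[C@H](c1ccc(OC)c(OC)c1)[C@H]2C | intermediate
17 | potassium 5-allyl-7-(3,4-dimethoxyphenyl)-1,3-dimethoxy-6-methyl-8-oxobicyclo[3.2.1]oct-2-en-2-olate (enolate of 16; ring configured as in 16) | C=CC[C@]12CC(OC)=C([O-])[C@](OC)(C1=O)[C@H](c1ccc(OC)c(OC)c1)[C@H]2C.[K+] | intermediate (not isolated)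
18 | (1S,5R,6R,7S)-5-allyl-7-(3,4-dimethoxyphenyl)-1,3-dimethoxy-6-methyl-8-oxobicyclo[3.2.1]oct-2-en-2-yl trifluoromethanesulfonate | C=CC[C@]12CC(OC)=C(OS(=O)(=O)C(F)(F)F)[C@](OC)(C1=O)[C@H](c1ccc(OC)c(OC)c1)[C@H]2C | intermediate
19 | (1S,5R,6R,7S)-5-allyl-7-(3,4-dimethoxyphenyl)-1,3-dimethoxy-6-methylbicyclo[3.2.1]oct-2-en-8-one | C=CC[C@]12CC(OC)=C[C@](OC)(C1=O)[C@H](c1ccc(OC)c(OC)c1)[C@H]2C | intermediate
20 | (1S,2S,5S,6R,7S)-5-allyl-7-(3,4-dimethoxyphenyl)-2-hydroperoxy-1,3-dimethoxy-6-methylbicyclo[3.2.1]oct-3-en-8-one | C=CC[C@]12C=C(OC)[C@H](OO)[C@](OC)(C1=O)[C@H](c1ccc(OC)c(OC)c1)[C@H]2C | intermediate (not isolated)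
21 | (1S,2S,5S,6R,7S)-5-allyl-7-(3,4-dimethoxyphenyl)-2-hydroxy-1,3-dimethoxy-6-methylbicyclo[3.2.1]oct-3-en-8-one (2-OH on the C8 face) | C=CC[C@]12C=C(OC)[C@H](O)[C@](OC)(C1=O)[C@H](c1ccc(OC)c(OC)c1)[C@H]2C | intermediate
22 | (1S,2S,5S,6R,7S)-5-allyl-7-(3,4-dimethoxyphenyl)-1,3-dimethoxy-6-methyl-8-oxobicyclo[3.2.1]oct-3-en-2-yl acetate | C=CC[C@]12C=C(OC)[C@H](OC(C)=O)[C@](OC)(C1=O)[C@H](c1ccc(OC)c(OC)c1)[C@H]2C | target

**Step count**

Total: 15 steps. Longest linear sequence: 15 steps from cyclohexane-1,2-dione; 9 enters at step 6.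

**Steps most likely to fail**

1. Step 7 (double 1,2-shift).
 - What may go wrong: migration of the benzylic cyclobutane carbon in place of the ring-fusion carbon, which would lead to a bicyclo[3.3.0]octanone, or Lewis-acid heterolysis of the donor–acceptor bond between the methoxy carbon and the benzylic carbon, which would lead to ring-opened or oxygen-closed products.

2. Step 6 ([2+2] photocycloaddition).
 - What may go wrong: ring closure in the head-to-tail sense, energy transfer to the styrene with E/Z isomerisation in place of cycloaddition, or a mixture of exo/endo and facial isomers from which 10 cannot be separated.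
 - Fallback: it sets out from 8 and comes back at 10. Reduction of 8 (NaBH4, CeCl3·7H2O, MeOH, −78 °C) would give (1R)-4-allyl-2-hydroxy-3-methoxycyclohex-3-en-1-yl acetate F1, and silylation (t-BuMe2SiCl, imidazole) would give the silyl ether F2, in which the ring double bond is an electron-rich enol ether. A hole-catalysed (radical-cation) [2+2] cycloaddition with 9 ((4-BrC6H4)3N SbCl6 cat., CH2Cl2, 0 °C, or Ru(bpz)3(PF6)2 with visible light) would fix the orientation by polarity. The radical cation of 9 is attacked at its CHMe carbon by the allyl-bearing enol ether carbon, and the benzylic carbon then closes onto the methoxy carbon, giving cyclobutane silyl ether F3. HF·pyridine would give the alcohol F4, and Dess–Martin oxidation would return 10 after the same separation of facial isomers.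

3. Step 14 (singlet-oxygen ene reaction).
 - What may go wrong: [2+2] addition of singlet oxygen to the enol ether and dioxetane cleavage of the C2–C3 bond in place of the ene reaction, or further oxidation of the product enol ether.
 - Fallback: it sets out from 19 and comes back at 21. Dimethyldioxirane (acetone/CH2Cl2, −78 °C) would epoxidise the enol ether, far faster than the terminal alkene and on the same C8 face, to the 2,3-epoxide F5. Me3SiOSO2CF3 with 2,6-lutidine would open it to the C3 oxocarbenium ion and remove a C4 proton (epoxide-to-allylic silyl ether isomerisation), giving the trimethylsilyl ether F6. Bu4NF buffered with AcOH would give 21.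

**Further compounds**

F1 | step 6 | (1R)-4-allyl-2-hydroxy-3-methoxycyclohex-3-en-1-yl acetate (C2 epimers) | C=CCC1=C(OC)C(O)[C@H](OC(C)=O)CC1
F2 | step 6 | (1R)-4-allyl-2-[(tert-butyldimethylsilyl)oxy]-3-methoxycyclohex-3-en-1-yl acetate (C2 epimers) | C=CCC1=C(OC)C(O[Si](C)(C)C(C)(C)C)[C@H](OC(C)=O)CC1
F3 | step 6 | 6-allyl-2-[(tert-butyldimethylsilyl)oxy]-8-(3,4-dimethoxyphenyl)-1-methoxy-7-methylbicyclo[4.2.0]octan-3-yl acetate (ring configured as in 10; C2 epimers) | C=CC[C@]12CC[C@@H](OC(C)=O)C(O[Si](C)(C)C(C)(C)C)[C@@]1(OC)[C@H](c1ccc(OC)c(OC)c1)[C@H]2C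
F4 | step 6 | 6-allyl-8-(3,4-dimethoxyphenyl)-2-hydroxy-1-methoxy-7-methylbicyclo[4.2.0]octan-3-yl acetate (ring configured as in 10; C2 epimers) | C=CC[C@]12CC[C@@H](OC(C)=O)C(O)[C@@]1(OC)[C@H](c1ccc(OC)c(OC)c1)[C@H]2C
F5 | step 14 | 5-allyl-7-(3,4-dimethoxyphenyl)-2,3-epoxy-1,3-dimethoxy-6-methylbicyclo[3.2.1]octan-8-one (epoxide oxygen on the C8 face) | C=CC[C@]12C[C@]3(OC)O[C@@H]3[C@](OC)(C1=O)[C@H](c1ccc(OC)c(OC)c1)[C@H]2C
F6 | step 14 | trimethylsilyl ether of 21, (1S,2S,5S,6R,7S)-5-allyl-7-(3,4-dimethoxyphenyl)-1,3-dimethoxy-6-methyl-2-[(trimethylsilyl)oxy]bicyclo[3.2.1]oct-3-en-8-one | C=CC[C@]12C=C(OC)[C@H](O[Si](C)(C)C)[C@](OC)(C1=O)[C@H](c1ccc(OC)c(OC)c1)[C@H]2C
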